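Readings and results are calculated with constants of no real substance, noise included.

No single first-order rate constant can carry the flask larch, as its readings show.

in all of them: starting material 0.19 M; gas 57 mM (held)

| run | free catalyst | temperature | remark | time |
|---|---|---|---|---|
| larch | 5 mol% | 5 °C | the very flask that is asked about, followed so far |  |
| maple | 3.4 mol% | −10 °C | run made earlier |  |
| flask | 5 mol% | 5 °C |  | 2.0 h |

| run | time / min | product / % | starting material / % |
|---|---|---|---|
| larch | 10.0 | 34.4 | 65.6 |
| larch | 20.0 | 51.5 | 48.0 |
| larch | 30.0 | 61.8 | 38.9 |
| larch | 60.0 | 75.1 | 23.3 |
| larch | 120 | 82.9 | 16.5 |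
| maple | 20.0 | 15.8 | 82.3 |
| maple | 40.0 | 31.8 | 67.6 |
| maple | 60.0 | 43.6 | 55.5 |
| maple | 80.0 | 54.4 | 44.9 |
| maple | 120 | 67.5 | 31.9 |

(readings scatter by 0.5 percentage points)

- east: at 2.0 h take out 90% of the product then present, then wait 4.0 h
- north-east: at 2.0 h raise the temperature by 25 K, then wait 4.0 h
- south: change nothing and wait 4.0 h more
- south-east: at 2.0 h add free catalyst, 100% of the amount charged, then wait 4.0 h

- what is taken out of product is counted as made
- the numbers in the tables scatter by 0.5 percentage points (one standard deviation)
- at the start none of the gas is in solution
- additions bring no volume worth counting

- product, in percent of the starting material first charged, at 2.0 h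
- the remedy with the largest gain of product, or "none" below 2 percentage points (east / north-east / south / south-east / none)
- product present, with what was taken out counted in, in percent of the starting material first charged, after north-east
- product present, with what was taken out counted in, in percent of the starting material first charged, after south

In larch, the first 10.0 min give 0.0422 /min, but the last hour gives 0.00626 /min, so the constant falls. Maple, by contrast, is pseudo-first-order: 0.00974 /min over its first reading and 0.00952 /min over all five, though its product reaches 67.5%. Product therefore seems not to slow the reaction, and this reckoning gives east the same figure as waiting. What falls in larch is taken to be living catalyst.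

The first estimate is direct: 2.0 h is the last larch reading, so product stands near 82.9%. The wait is the weak link. Catalyst dying at a constant fractional rate leaves a finite total of conversion, but the doubling steps do not shrink much. Suppose instead that catalyst dies in pairs, second order in itself. Late on, living catalyst falls inversely with time, the rate constant goes as a/t, and its integral is a ln t. The doubling step, the natural logarithm of the ratio of c(starting material) at the start and end of a doubling of time, then stays constant. Read as what is not yet product, it is 0.428 from 30.0 min to 60.0 min, then 0.376 from 60.0 min to 120 min. Carried to 6.00 h, this gives 90.6% for south. Fresh catalyst equal to the charge should repeat the flask's own first 4.0 h, which is 2.0 h plus one doubling, giving 98.0%, more than waiting. The doubling step is read from larch at 5 °C, so it gives no figure for north-east, and this reckoning leaves that option open.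

The forecast gives 83.2%, south-east, 83.6% for north-east and 85% for south, on the ground that “Waiting adds roughly 1.5–2 points”. It parts from this reckoning on the wait.

The flask gives 83.7% and south-east, with gains of 14 percentage points for south-east, 7.7 points for south, 7.7 points for east and 7.2 points for north-east. South ends at 91.4%, north-east at 90.9%.

    partner → decomposed reagent (k = 0.0990 /min, Ea = 80.0 kJ/mol)
    starting material + catalyst intermediate A ⇌ catalyst intermediate B (K = 10.0 /M, k = 23.0 /M/min, Ea = 36.0 kJ/mol, ΔH = −68.0 kJ/mol)
    partner + free catalyst ⇌ catalyst intermediate A (K = 44.0 /M, k = 90.0 /M/min, Ea = 46.0 kJ/mol, ΔH = 31.0 kJ/mol)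
    2 catalyst intermediate A → spent catalyst (k = 23.0 /M/min, Ea = 44.0 kJ/mol)
    gas ⇌ partner, rate k5*(csat - [partner]) (kL = 2.60 /min)
    catalyst intermediate B → free catalyst + product (k = 4.20 /min, Ea = 77.0 kJ/mol)
    (constants at 5 °C)

At 0.749 h, starting material uses catalyst intermediate A 31 times as fast as pairing into spent catalyst does, yet spent catalyst holds 94.2% of the catalyst at 2.00 h. Carried to 20.0 h, the doubling step gives 95.1%, and this flask stands at 95.4%. With pair death, a larger loading acts as proportionally longer time, so the step gives 89.4% for the neighbour charged with 12 mol%, which stands at 90.4% at 2.00 h.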